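## Structural features

- The target is a C30 bis-decalin carrying a 2,5-bis(sulfooxy)benzyl group. Numbering used throughout: C1–C10 for the left decalin (ring A = C1–C6 with the exocyclic methylene on C1, ring B = C5–C10), C11–C12 for the tether, C13–C22 for the right decalin (ring C = C13–C18, ring D = C17–C22).
- The left decalin is trans-fused. Calling the face of H5 α and the face of the C6 tether β, C10 is quaternary (methyl β, benzyl α) and C9 carries an α methyl, which is therefore axial and trans to the C10 methyl. C6 is a second quaternary centre joining ring A, ring B and the tether.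
- In the right decalin the quaternary C13 (methyl, tether) stands next to C14 (methyl cis to the C13 methyl) and to the ring-fusion carbon C18, whose hydrogen is cis to the tether. The only unsaturation is the hindered trisubstituted C16=C17 alkene beside the gem-dimethyl carbon C22.
- Fragile groups are the two aryl hydrogen sulfates (strong, hydrolytically labile acids), the hydroquinone behind them, the acid-sensitive C1 methylene, and the C16=C17 alkene, which excludes unselective hydrogenation, electrophilic epoxidation and allylic oxidation once ring C exists.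
- The real difficulty is stereochemical. Each half has a quaternary centre flanked by further stereocentres, and the halves communicate only through a flexible tether, so their absolute configurations must be set independently.
- The axial C9 methyl is a particular trap: any reagent that delivers hydrogen to an sp2 C9 would approach from the open α face and give the C9 epimer.
- The key step exploits ring C. It is a cyclohexene whose alkene (C16=C17) is the central bond of a 1-vinylcyclohexene, and the cis methyls on C13 and C14 correspond to the carbonyl and acetal carbons of a butenolide. One Diels–Alder reaction can therefore form C13–C18 and C14–C15 and set C13, C14 and C18.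

## Logic of the disconnections

**43 ⇒ 41.** The two aryl O–S bonds are cut first, because the sulfate monoesters are the most labile groups and make every earlier intermediate ionic. The gain is a neutral, chromatographable 41. The demand is a sulfation that leaves two alkenes alone, which a pyridine-buffered SO3 complex meets.

**41 ⇒ 39 ⇒ 38 ⇒ 37.** The O–CH3 bonds, the C1=CH2 bond and the C1 ketal are functional-group operations. Methyl ethers are chosen because they survive dissolving metal, strong base and hot hydrazine; the price is an oxidative unmasking through a quinone. The methylene is placed late so that it never meets acid or hydrogenation conditions. The ketal exists only to keep C1 silent while C5, C9 and C10 are built.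

**37 ⇒ 35 ⇒ 33.** The C9–CH3 bond is cut, with a temporary carbonyl on C7 as the activating group. The reason is the axial α methyl on C9. It must arrive as a carbon nucleophile on the α face of a C9 that already carries its hydrogen; reduction of a C9 methylene would give the epimer. The demand is a conjugate addition anti to the axial C10 methyl, followed by removal of a hindered carbonyl.

**33 ⇒ 32 ⇒ 30 ⇒ 29 ⇒ 27.** These steps move the carbonyl from C9, where the annulation puts it, to C7, where it activates C9. No skeletal bond is cut. The cost is four steps of functional-group transposition, all compatible with the C16=C17 alkene.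

**27 ⇒ 24 + 25.** The C10–CH2Ar bond and the C5–H bond are cut together. This removes the arene, the C10 quaternary centre and the ring-fusion stereocentre in one operation. The demand is a reductive alkylation in which protonation at C5 and alkylation at C10 both occur anti to the axial C6 substituent.

**24 ⇒ 23 ⇒ 22.** Removal of the ketal and cutting C5=C10 opens ring B to a triketone. The gain is that C6 becomes the only stereochemical problem of the left half at this stage. The demand is catalyst control over two diastereotopic carbonyls in the presence of a remote chiral substituent.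

**22 ⇒ 20 + 21, then 20 ⇒ 17 + 18.** The C6–C7 bond (Michael addition) and the C6–C11 bond (reductive alkylation of the dione by an aldehyde) are cut. All of the left half then comes from two cheap achiral building blocks, and the right half is reduced to an aldehyde on the tether. The demand is C-alkylation, not O-alkylation, of the dione.

**17 ⇒ 16 ⇒ 15 ⇒ 14 ⇒ 13 ⇒ 12.** The tether aldehyde is traced to a benzyl ether, and the two methyls on C13 and C14 to two CH2OH groups and then to the lactone carbonyl and acetal carbon of 12. The demand is deoxygenation of a neopentyl CH2O group.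

**12 ⇒ 4 + 11.** The C13–C18 and C14–C15 bonds are cut (retro-Diels–Alder). Ring C, the quaternary C13 and all three stereocentres of the right half disappear at once. The demand is regio-, endo- and facial selectivity with a trisubstituted dienophile.

**11 ⇒ 9 + 10, 9 ⇒ 7, 7 ⇒ 5 + 6.** The acetal C–O bond is cut to release the auxiliary; the butenolide is traced to a furan, and the side chain to a cross-coupling.
- The side chain must end up α to the lactone carbonyl. Plain 3-alkylfurans tend to give the β isomer on photooxygenation. The furan therefore carries a formyl group on C2, which is expelled and marks the carbon that becomes the carbonyl.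
- The ether is benzyl because it survives the acidic acetalisation and both hydride steps.

**4 ⇒ 3 ⇒ 1.** The vinyl–ring bond is cut to an enol triflate. This fixes the diene regiochemistry and avoids a cationic dehydration next to a quaternary carbon.

## Other disconnections considered

**Alternative 1:** The cut is the C9–C10 bond of ring B.
- **Forward step:** the silyl ketene acetal of the ring-A-fused δ-lactone A2 (carbonyl carbon on C10, ring oxygen and a (Z)-propenyl group on C7) would undergo an Ireland–Claisen rearrangement. C10 bonds to the propenyl terminus C9, the lactone contracts to ring B, and the acid A1 with C7=C8 results.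
- **In favour:** one concerted step makes the quaternary C10 and the adjacent C9 together. Their relative configuration follows from the alkene geometry and the boat-like transition state forced by ring contraction. On the C9/C10 pair it is better than the chosen plan, which spends steps 17–22 on the axial C9 methyl.
- **Against:** A2 must already hold C5, C6 and C7 correctly. The ketene acetal is fully substituted at C10, which slows the rearrangement. The carboxyl of A1 must be reduced to a neopentyl methyl and the C7=C8 alkene saturated. Most seriously, A1 carries only a silyloxyethyl stub, so the right decalin with three stereocentres would have to be grown later from the end of a flexible chain.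
- **Comparison:** mechanistically the sigmatropic step is as predictable as the cycloaddition (equal). Structurally it solves the easier half and leaves the harder one open. In step count it would not be shorter, since lactone assembly, carboxyl reduction and a late synthesis of rings C and D replace the annulation sequence.

**Alternative 2:** The cut is C5=C10 of ring B in a substrate that already contains the right decalin.
- **Forward step:** a chiral amine would turn the pentan-3-one arm of triketone A4 into an enamine whose C10 attacks one of the two diastereotopic ring carbonyls; dehydration gives enedione A3 and fixes C6.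
- **In favour:** chirality is catalytic, the building blocks are cheap, and the absolute configuration of the left half is chosen by the catalyst enantiomer, independently of the right half.
- **Equal point:** A4 and A3 are identical with 22 and 23, so the chosen plan uses this same closure as step 14. On ring B and C6 the two plans are equal.
- **Against, as the step that carries the strategy:** it forms one ring and one stereocentre, presupposes the whole right half, and relies on a catalyst acting on a substrate with a large C6 substituent. That is less secure than a substrate-controlled cycloaddition.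
- **Comparison:** the aldol delivers less structure per step and leaves the quaternary C13 and its neighbours to other chemistry. If ring C were made by another route the total would be at least as long.

**Alternative 3:** The cut is the C16=C17 alkene of ring C.
- **Forward step:** low-valent titanium from TiCl3 and the Zn–Cu couple would couple the C16 aldehyde and the C17 ring ketone of keto aldehyde A6 and deoxygenate the pinacolate to A5.
- **In favour:** the alkene position is dictated by the two carbonyl carbons, so no regiochemical or endo/exo question arises. On this point it is better than the cycloaddition. A5 is the silyl analogue of 15, so the later route would be the same (equal).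
- **Against:** the step creates no stereocentre. C13, C14 and C18 must all be present in A6, as a quaternary/tertiary pair on an open chain plus a centre α to the ketone that can epimerise. The ketone sits beside a gem-dimethyl carbon, so the coupling is hindered and needs excess titanium at high dilution. A6 itself would require a long synthesis.
- **Comparison:** the cycloaddition forms two C–C bonds, one ring and three stereocentres stereospecifically from two simple partners. The carbonyl coupling forms one C=C bond through radical and pinacol intermediates. In step economy the chosen plan is clearly ahead.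

Key step: step 6

Remark: the target is taken as the free bis(hydrogen sulfate) as drawn. It is released from its pyridinium salt only in the last operation and kept cold, because aryl hydrogen sulfates are strong, hydrolytically labile acids.

Remark: the configurations were checked atom by atom. A (5R) acetal, attack anti to the menthyloxy group and endo orientation lead to (13S,14R,18R), as the target requires. The sense needed at C6 is opposite to that delivered by L-amino acids in this annulation, hence D-phenylalanine in step 14.

Step 1
Reactants: 1 2,2-dimethylcyclohexanone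
Product: 3 6,6-dimethylcyclohex-1-en-1-yl trifluoromethanesulfonate, via lithium enolate 2 (not isolated)
Conditions: LiN(iPr)2, THF, −78 °C; then PhNTf2, −78 °C → rt
Reagents that add atoms: N-phenylbis(trifluoromethanesulfonimide), O=S(=O)(N(c1ccccc1)S(=O)(=O)C(F)(F)F)C(F)(F)F
Why: The ketone can enolise only toward C6, and O-sulfonylation of the lithium enolate by the triflimide gives the alkenyl triflate (enol triflate formation); no stereocentre is involved.

Step 2
Reactants: 3 6,6-dimethylcyclohex-1-en-1-yl trifluoromethanesulfonate
Product: 4 6,6-dimethyl-1-vinylcyclohexene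
Conditions: vinylboronic acid pinacol ester, Pd(PPh3)4 (3 mol %), K3PO4, 1,4-dioxane/H2O, 80 °C
Reagents that add atoms: 4,4,5,5-tetramethyl-2-vinyl-1,3,2-dioxaborolane, C=CB1OC(C)(C)C(C)(C)O1
Why: Suzuki–Miyaura coupling of an alkenyl triflate with a vinylboronate; the diene is formed with defined regiochemistry and without a cationic dehydration that could shift a methyl group next to the quaternary carbon.

Step 3
Reactants: 5 3-bromofuran-2-carbaldehyde; 6 potassium [2-(benzyloxy)ethyl]trifluoroborate
Product: 7 3-[2-(benzyloxy)ethyl]furan-2-carbaldehyde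
Conditions: Pd(OAc)2 (5 mol %), 2-dicyclohexylphosphino-2',6'-diisopropoxybiphenyl (10 mol %), Cs2CO3, toluene/H2O, 85 °C
Reagents that add atoms: none
Why: sp2–sp3 Suzuki–Miyaura coupling of a heteroaryl bromide with a primary alkyltrifluoroborate; the bulky electron-rich phosphine should favour reductive elimination over β-hydride elimination, and the non-enolisable aldehyde tolerates the carbonate base.

Step 4
Reactants: 7 3-[2-(benzyloxy)ethyl]furan-2-carbaldehyde
Product: 9 3-[2-(benzyloxy)ethyl]-5-hydroxyfuran-2(5H)-one, via furan endoperoxide 8 (not isolated)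
Conditions: O2, 5,10,15,20-tetraphenylporphyrin (cat.), visible light, CH2Cl2/MeOH, −20 °C → rt
Reagents that add atoms: dioxygen, O=O
Why: Singlet oxygen adds across C2/C5 of the furan ([4+2] photooxygenation), methanol adds to the formyl group and the endoperoxide fragments with loss of methyl formate; the carbon that carried the formyl group becomes the lactone carbonyl, so the side chain should end up on C3 (α) and not on C4.

Step 5
Reactants: 9 3-[2-(benzyloxy)ethyl]-5-hydroxyfuran-2(5H)-one; 10 (1R,2S,5R)-(−)-menthol
Product: 11 (5R)-3-[2-(benzyloxy)ethyl]-5-{[(1R,2S,5R)-5-methyl-2-(propan-2-yl)cyclohexyl]oxy}furan-2(5H)-one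
Conditions: p-TsOH·H2O (cat.), toluene, reflux, Dean–Stark; crystallisation from heptane, mother liquor re-equilibrated with the same acid
Reagents that add atoms: none
Why: Acid-catalysed acetalisation through the cyclic oxocarbenium ion gives both C5 epimers, which are diastereomers because of the menthyl group; the (5R) epimer is to be taken by crystallisation and the rest recycled by acid epimerisation, so C5 is set by resolution with the auxiliary.

Step 6
Reactants: 4 6,6-dimethyl-1-vinylcyclohexene; 11 (5R)-3-[2-(benzyloxy)ethyl]-5-(menthyloxy)furan-2(5H)-one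
Product: 12 (3R,3aR,9aS,9bS)-9b-[2-(benzyloxy)ethyl]-6,6-dimethyl-3-{[(1R,2S,5R)-menthyl]oxy}-3a,4,6,7,8,9,9a,9b-octahydronaphtho[1,2-c]furan-1(3H)-one (endo adduct)
Conditions: neat, 4 (4 equiv), 2,6-di-tert-butyl-4-methylphenol (cat.), sealed tube, 130 °C
Reagents that add atoms: none
Why: The reaction is a concerted, asynchronous, suprafacial [4+2] cycloaddition of the s-cis diene C15=C16–C17=C18 to the butenolide alkene C13=C14, and its closest known type is the thermal endo Diels–Alder reaction of 5-alkoxyfuran-2(5H)-ones with semicyclic dienes. Ring C is closed as the cycloadduct ring itself, both of its new bonds (C13–C18 and C14–C15) forming in the same step, so no separate cyclisation mode applies. C13 and C14 come out cis because the dienophile is a ring alkene that adds suprafacially, and their absolute configuration is fixed by approach of the diene anti to the menthyloxy group on the acetal carbon. C18 is fixed by the endo orientation, which puts the lactone carbonyl under C16–C17 and so places C19 cis to the two lactone carbons and the tether cis to H18. Regioselectivity is needed and should come from the lactone carbonyl, which makes C14 the most electrophilic carbon, and from the diene, whose largest HOMO coefficient lies on the unsubstituted terminus C15, so that the C14–C15 bond leads and the more congested C13–C18 bond follows. Endo selectivity is supported by secondary overlap with the carbonyl and by the gem-dimethyl carbon C22, which would clash with the tether in the exo arrangement. Because the dienophile is trisubstituted the reaction is run neat, hot and with excess diene.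

Step 7
Reactants: 12 endo cycloadduct
Product: 13 [(1S,2R,8aS)-1-[2-(benzyloxy)ethyl]-5,5-dimethyl-1,2,3,5,6,7,8,8a-octahydronaphthalene-1,2-diyl]dimethanol
Conditions: LiAlH4, THF, 0 °C → reflux; aqueous NaOH work-up
Reagents that add atoms: none
Why: Hydride reduction opens the lactone, the hemiacetal alkoxide expels mentholate and the liberated aldehyde is reduced as well, so both carbons end as CH2OH and the auxiliary is recovered (LiAlH4 reduction of a lactone acetal); no stereocentre is touched.

Step 8
Reactants: 13 diol
Product: 14 bis(methanesulfonate) of 13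
Conditions: MsCl, Et3N, CH2Cl2, −10 → 0 °C
Reagents that add atoms: methanesulfonyl chloride, CS(=O)(=O)Cl
Why: Sulfonylation of two primary alcohols; excess reagent in the cold should form the bis-mesylate faster than a mono-mesylate can close to the cyclic ether.

Step 9
Reactants: 14 bis(methanesulfonate)
Product: 15 ({2-[(1S,2R,8aR)-1,2,5,5-tetramethyl-1,2,3,5,6,7,8,8a-octahydronaphthalen-1-yl]ethoxy}methyl)benzene
Conditions: LiEt3BH (excess), THF, reflux
Reagents that add atoms: none
Why: SN2 displacement of primary sulfonates by the strongly nucleophilic triethylborohydride; the CH2 on C14 should react readily and the neopentyl CH2 on C13 needs reflux, while the benzyl ether and the alkene are inert.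

Step 10
Reactants: 15 benzyl ether
Product: 16 2-[(1S,2R,8aR)-1,2,5,5-tetramethyl-1,2,3,5,6,7,8,8a-octahydronaphthalen-1-yl]ethan-1-ol
Conditions: Li, NH3(l), THF, −78 °C; NH4Cl
Reagents that add atoms: none
Why: Dissolving-metal cleavage of the benzylic C–O bond (Birch-type debenzylation); an isolated trisubstituted alkene is not reduced under these conditions, which is why hydrogenolysis is avoided.

Step 11
Reactants: 16 alcohol
Product: 17 [(1S,2R,8aR)-1,2,5,5-tetramethyl-1,2,3,5,6,7,8,8a-octahydronaphthalen-1-yl]acetaldehyde
Conditions: 1,1,1-triacetoxy-1,1-dihydro-1,2-benziodoxol-3(1H)-one (Dess–Martin periodinane), CH2Cl2, 0 °C → rt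
Reagents that add atoms: none
Why: Dess–Martin oxidation of a primary alcohol to the aldehyde under near-neutral conditions; C12 is not a stereocentre, so enolisation is harmless.

Step 12
Reactants: 17 aldehyde; 18 cyclohexane-1,3-dione
Product: 20 2-{2-[(1S,2R,8aR)-1,2,5,5-tetramethyl-1,2,3,5,6,7,8,8a-octahydronaphthalen-1-yl]ethyl}cyclohexane-1,3-dione, via alkylidene dione 19 (not isolated)
Conditions: diethyl 2,6-dimethyl-1,4-dihydropyridine-3,5-dicarboxylate, L-proline (10 mol %), CH2Cl2, rt
Reagents that add atoms: none
Why: Three-component reductive alkylation: amine-catalysed Knoevenagel condensation gives the alkylidene dione, which is reduced at once by hydride transfer from the dihydropyridine, so the C6–C11 bond is made by C-alkylation without the O-alkylation an alkyl halide would give.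

Step 13
Reactants: 20 2-alkylcyclohexane-1,3-dione; 21 pent-1-en-3-one
Product: 22 2-(3-oxopentyl)-2-{2-[(1S,2R,8aR)-1,2,5,5-tetramethyl-1,2,3,5,6,7,8,8a-octahydronaphthalen-1-yl]ethyl}cyclohexane-1,3-dione
Conditions: Et3N (cat.), MeCN, rt → 40 °C
Reagents that add atoms: none
Why: Base-catalysed Michael addition of the dione to the vinyl ketone forms C6–C7 and makes C6 quaternary but still prochiral.

Step 14
Reactants: 22 triketone
Product: 23 (8aR)-5-methyl-8a-{2-[(1S,2R,8aR)-1,2,5,5-tetramethyl-1,2,3,5,6,7,8,8a-octahydronaphthalen-1-yl]ethyl}-3,4,8,8a-tetrahydronaphthalene-1,6(2H,7H)-dione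
Conditions: D-phenylalanine (1 equiv), (1R)-(−)-10-camphorsulfonic acid (0.5 equiv), DMF, 30 °C → 70 °C
Reagents that add atoms: none
Why: Amino-acid-mediated intramolecular aldol condensation (Hajos–Parrish–Eder–Sauer–Wiechert type): the enamine of the pentanone arm attacks one of the two diastereotopic ring carbonyls through a hydrogen-bonded transition state and dehydration gives the enone, closing ring B and setting C6. The D-amino acid is chosen because L-amino acids give the opposite sense at the quaternary carbon, and the right half, three bonds away, should not override the catalyst.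

Step 15
Reactants: 23 enedione
Product: 24 C1 ethylene ketal of 23
Conditions: ethylene glycol, p-TsOH·H2O (cat.), 4 Å molecular sieves, CH2Cl2, rt
Reagents that add atoms: ethane-1,2-diol, OCCO
Why: Selective ketalisation of the saturated C1 ketone, the conjugated C9 carbonyl being much less electrophilic; the ketal keeps C1 from being enolised or reduced in step 16.

Step 16
Reactants: 24 C1 ketal enone; 25 2-(bromomethyl)-1,4-dimethoxybenzene
Product: 27 10α-(2,5-dimethoxybenzyl)-10β-methyl-5α-H C9 ketone (C1 ketal), via lithium enolate 26 (not isolated)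
Conditions: Li, NH3(l), THF, −78 °C; then 25, THF, −78 → −33 °C; NH4Cl
Reagents that add atoms: none
Why: Reductive alkylation of an octalone: electron transfer gives the C9 enolate, with C5 protonated by ammonia axially and anti to the C6 substituent (trans-decalin). The benzyl bromide then attacks C10 from the α face, away from the axial C6 tether, which leaves the methyl β.

Step 17
Reactants: 27 benzylated C9 ketone
Product: 29 7-en-9-one (C1 ketal), via lithium enolate 28 (not isolated)
Conditions: LiN(iPr)2, THF, −78 °C; then N-tert-butylbenzenesulfinimidoyl chloride, −78 °C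
Reagents that add atoms: none
Why: The ketone can enolise only toward C8 because C10 is quaternary; sulfenylation of the enolate by the sulfinimidoyl chloride and spontaneous elimination of the sulfenamide give the enone (one-pot dehydrogenation of a ketone enolate).

Step 18
Reactants: 29 7-en-9-one
Product: 30 7α,8α-epoxy-9-one (C1 ketal)
Conditions: H2O2 (30 % aq.), NaOH, MeOH/THF, 0 °C → rt
Reagents that add atoms: hydrogen peroxide, OO
Why: Weitz–Scheffer nucleophilic epoxidation: hydroperoxide adds to C7 and closes on C8, leaving the electron-rich C16=C17 alkene and the arene untouched; attack anti to the axial C6 tether is expected, but the configuration is erased again in step 20.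

Step 19
Reactants: 30 epoxy ketone
Product: 32 8-en-7α-ol (C1 ketal), via epoxy hydrazone 31 (not isolated)
Conditions: N2H4·H2O, AcOH (cat.), MeOH, 0 °C → rt
Reagents that add atoms: none
Why: Wharton transposition: the epoxy hydrazone fragments with loss of nitrogen to the allylic alcohol, moving the oxygen from C9 to C7 and the alkene to C8=C9.

Step 20
Reactants: 32 allylic alcohol
Product: 33 8-en-7-one (C1 ketal)
Conditions: Dess–Martin periodinane, CH2Cl2, 0 °C → rt
Reagents that add atoms: none
Why: Oxidation of the secondary allylic alcohol gives the enone in which C9 is the β-carbon and still carries its hydrogen.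

Step 21
Reactants: 33 8-en-7-one
Product: 35 9α-methyl-7-one (C1 ketal), via lithium enolate 34 (not isolated)
Conditions: Me2CuLi (from MeLi and CuI), Et2O, −40 → 0 °C; NH4Cl
Reagents that add atoms: lithium dimethylcuprate, [Li+].C[Cu-]C
Why: Conjugate addition of a Gilman cuprate: the methyl enters C9 axially and anti to the axial β methyl on the neighbouring quaternary C10, that is from the α face, which gives the axial C9 methyl trans to the C10 methyl. A hydrogen delivered to a C9 methylene would come from this same face and give the epimer, which is why the carbon is brought in as the nucleophile.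

Step 22
Reactants: 35 9α-methyl-7-one
Product: 37 9α-methyl C1 ketal with C7 as CH2, via hydrazone 36 (not isolated)
Conditions: N2H4·H2O, KOH, diethylene glycol, 130 °C then 200 °C
Reagents that add atoms: none
Why: Wolff–Kishner reduction (Huang–Minlon procedure) removes the C7 carbonyl, which served only as an activating group; C9 is β to it and cannot epimerise, and the ketal, aryl ethers and alkene are stable to hot KOH.

Step 23
Reactants: 37 C1 ketal
Product: 38 9α-methyl C1 ketone
Conditions: 1 M HCl, THF, rt
Reagents that add atoms: water, O
Why: Acid hydrolysis of the dioxolane; dilute acid at room temperature should spare the C16=C17 alkene, and C1 has no epimerisable neighbour.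

Step 24
Reactants: 38 C1 ketone
Product: 39 1-methylidene hydroquinone dimethyl ether
Conditions: Ph3PCH3Br, KOtBu, toluene, 90 °C
Reagents that add atoms: methyltriphenylphosphonium bromide, C[P+](c1ccccc1)(c1ccccc1)c1ccccc1.[Br-]
Why: Wittig methylenation of a hindered ketone flanked by the quaternary C6; excess ylide in hot toluene is the usual answer to such neopentyl carbonyls.

Step 25
Reactants: 39 hydroquinone dimethyl ether
Product: 41 1-methylidene hydroquinone, via quinone 40 (not isolated)
Conditions: (NH4)2Ce(NO3)6, MeCN/H2O, 0 °C; then Na2S2O4 (aq.), rt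
Reagents that add atoms: water, O
Why: Oxidative demethylation of a hydroquinone dimethyl ether by tetravalent cerium (two one-electron oxidations, water adds at the ipso carbons, methanol leaves) gives the quinone, which dithionite reduces in the same flask; the alkenes should be inert to both reagents in the cold.

Step 26
Reactants: 41 hydroquinone
Product: 43 target bis(hydrogen sulfate), via bis(pyridinium) salt 42 (not isolated)
Conditions: SO3·pyridine, pyridine, 50 °C; then sulfonic acid cation-exchange resin (H+ form), MeOH/H2O, 0 °C
Reagents that add atoms: sulfur trioxide–pyridine complex, [O-]S(=O)(=O)[n+]1ccccc1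
Why: O-Sulfation of both phenols by the SO3–pyridine complex; exchange of pyridinium for protons on the resin at 0 °C gives the free acid, which should be kept cold and dilute because it is strong enough to isomerise its own C1 methylene.

## Compound list

1 | 2,2-dimethylcyclohexanone | CC1(C)CCCCC1=O | starting material
2 | lithium 6,6-dimethylcyclohex-1-en-1-olate | [Li+].[O-]C1=CCCCC1(C)C | intermediate
3 | 6,6-dimethylcyclohex-1-en-1-yl trifluoromethanesulfonate | CC1(C)CCCC=C1OS(=O)(=O)C(F)(F)F | intermediate
4 | 6,6-dimethyl-1-vinylcyclohexene | C=CC1=CCCCC1(C)C | intermediate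
5 | 3-bromofuran-2-carbaldehyde | O=Cc1occc1Br | starting material
6 | potassium [2-(benzyloxy)ethyl]trifluoroborate | [K+].F[B-](F)(F)CCOCc1ccccc1 | starting material
7 | 3-[2-(benzyloxy)ethyl]furan-2-carbaldehyde | O=Cc1occc1CCOCc1ccccc1 | intermediate
8 | 6-[2-(benzyloxy)ethyl]-2,3,7-trioxabicyclo[2.2.1]hept-5-ene-1-carbaldehyde (furan endoperoxide, racemic) | O=CC12OOC(O1)C=C2CCOCc1ccccc1 | intermediate
9 | 3-[2-(benzyloxy)ethyl]-5-hydroxyfuran-2(5H)-one (racemic hemiacetal) | O=C1OC(O)C=C1CCOCc1ccccc1 | intermediate
10 | (1R,2S,5R)-(−)-menthol | C[C@@H]1CC[C@H]([C@@H](C1)O)C(C)C | starting material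
11 | (5R)-3-[2-(benzyloxy)ethyl]-5-{[(1R,2S,5R)-5-methyl-2-(propan-2-yl)cyclohexyl]oxy}furan-2(5H)-one | O=C1C(CCOCc2ccccc2)=C[C@H](O[C@@H]2C[C@H](C)CC[C@H]2C(C)C)O1 | intermediate
12 | (3R,3aR,9aS,9bS)-9b-[2-(benzyloxy)ethyl]-6,6-dimethyl-3-{[(1R,2S,5R)-menthyl]oxy}-3a,4,6,7,8,9,9a,9b-octahydronaphtho[1,2-c]furan-1(3H)-one; endo adduct, lactone cis-fused, menthyloxy trans to C4, C9 cis to the lactone carbons | c1ccccc1COCC[C@@]1(C4=O)[C@H]([C@H](O[C@@H]5C[C@H](C)CC[C@H]5C(C)C)O4)CC=C3[C@@H]1CCCC3(C)C | intermediate
13 | [(1S,2R,8aS)-1-[2-(benzyloxy)ethyl]-5,5-dimethyl-1,2,3,5,6,7,8,8a-octahydronaphthalene-1,2-diyl]dimethanol | c1ccccc1COCC[C@@]1(CO)[C@H](CO)CC=C3[C@@H]1CCCC3(C)C | intermediate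
14 | bis(methanesulfonate) of 13, configuration unchanged | c1ccccc1COCC[C@@]1(COS(C)(=O)=O)[C@H](COS(C)(=O)=O)CC=C3[C@@H]1CCCC3(C)C | intermediate
15 | ({2-[(1S,2R,8aR)-1,2,5,5-tetramethyl-1,2,3,5,6,7,8,8a-octahydronaphthalen-1-yl]ethoxy}methyl)benzene | c1ccccc1COCC[C@@]1(C)[C@H](C)CC=C3[C@@H]1CCCC3(C)C | intermediate
16 | 2-[(1S,2R,8aR)-1,2,5,5-tetramethyl-1,2,3,5,6,7,8,8a-octahydronaphthalen-1-yl]ethan-1-ol | OCC[C@@]1(C)[C@H](C)CC=C2[C@@H]1CCCC2(C)C | intermediate
17 | [(1S,2R,8aR)-1,2,5,5-tetramethyl-1,2,3,5,6,7,8,8a-octahydronaphthalen-1-yl]acetaldehyde | O=CC[C@@]1(C)[C@H](C)CC=C2[C@@H]1CCCC2(C)C | intermediate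
18 | cyclohexane-1,3-dione | O=C1CCCC(=O)C1 | starting material
19 | 2-{2-[(1S,2R,8aR)-1,2,5,5-tetramethyl-1,2,3,5,6,7,8,8a-octahydronaphthalen-1-yl]ethylidene}cyclohexane-1,3-dione | O=C1CCCC(=O)C1=CC[C@@]2(C)[C@H](C)CC=C3[C@@H]2CCCC3(C)C | intermediate
20 | 2-{2-[(1S,2R,8aR)-1,2,5,5-tetramethyl-1,2,3,5,6,7,8,8a-octahydronaphthalen-1-yl]ethyl}cyclohexane-1,3-dione | O=C1CCCC(=O)C1CC[C@@]2(C)[C@H](C)CC=C3[C@@H]2CCCC3(C)C | intermediate
21 | pent-1-en-3-one | C=CC(=O)CC | starting material
22 | 2-(3-oxopentyl)-2-{2-[(1S,2R,8aR)-1,2,5,5-tetramethyl-1,2,3,5,6,7,8,8a-octahydronaphthalen-1-yl]ethyl}cyclohexane-1,3-dione | O=C1CCCC(=O)C1(CCC(=O)CC)CC[C@@]2(C)[C@H](C)CC=C3[C@@H]2CCCC3(C)C | intermediate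
23 | (8aR)-5-methyl-8a-{2-[(1S,2R,8aR)-1,2,5,5-tetramethyl-1,2,3,5,6,7,8,8a-octahydronaphthalen-1-yl]ethyl}-3,4,8,8a-tetrahydronaphthalene-1,6(2H,7H)-dione | O=C1CCCC2=C(C)C(=O)CC[C@@]12CC[C@@]3(C)[C@H](C)CC=C4[C@@H]3CCCC4(C)C | intermediate
24 | C1 ethylene ketal of 23: (8a'R)-5'-methyl-8a'-(right-half ethyl)-3',4',8',8a'-tetrahydro-2'H-spiro[1,3-dioxolane-2,1'-naphthalen]-6'(7'H)-one | O1CCOC12CCCC3=C(C)C(=O)CC[C@@]23CC[C@@]4(C)[C@H](C)CC=C5[C@@H]4CCCC5(C)C | intermediate
25 | 2-(bromomethyl)-1,4-dimethoxybenzene | COc1ccc(OC)c(CBr)c1 | starting material
26 | lithium C9 enolate (C9=C10) of the 5α-H C1 ketal, tether on C6 β | O1CCOC12CCC[C@H]3[C@@]2(CC[C@@]4(C)[C@H](C)CC=C5[C@@H]4CCCC5(C)C)CCC([O-])=C3C.[Li+] | intermediate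
27 | trans-fused C1 ketal C9 ketone: 5α-H, 6β-tether, 10β-methyl, 10α-(2,5-dimethoxybenzyl) | O1CCOC12CCC[C@H]3[C@@]2(CC[C@@]4(C)[C@H](C)CC=C5[C@@H]4CCCC5(C)C)CCC(=O)[C@]3(C)Cc6cc(OC)ccc6OC | intermediate
28 | lithium C8=C9 enolate of 27 | O1CCOC12CCC[C@H]3[C@@]2(CC[C@@]4(C)[C@H](C)CC=C5[C@@H]4CCCC5(C)C)CC=C([O-])[C@]3(C)Cc6cc(OC)ccc6OC.[Li+] | intermediate
29 | 7-en-9-one: 27 with a C7=C8 double bond | O1CCOC12CCC[C@H]3[C@@]2(CC[C@@]4(C)[C@H](C)CC=C5[C@@H]4CCCC5(C)C)C=CC(=O)[C@]3(C)Cc6cc(OC)ccc6OC | intermediate
30 | 7α,8α-epoxy-9-one (epoxide anti to the C6 tether) | O1CCOC12CCC[C@H]3[C@@]2(CC[C@@]4(C)[C@H](C)CC=C5[C@@H]4CCCC5(C)C)[C@@H]7O[C@@H]7C(=O)[C@]3(C)Cc6cc(OC)ccc6OC | intermediate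
31 | C9 hydrazone of 30 | O1CCOC12CCC[C@H]3[C@@]2(CC[C@@]4(C)[C@H](C)CC=C5[C@@H]4CCCC5(C)C)[C@@H]7O[C@@H]7C(=NN)[C@]3(C)Cc6cc(OC)ccc6OC | intermediate
32 | 8-en-7α-ol (allylic alcohol, C8=C9) | O1CCOC12CCC[C@H]3[C@@]2(CC[C@@]4(C)[C@H](C)CC=C5[C@@H]4CCCC5(C)C)[C@H](O)C=C[C@]3(C)Cc6cc(OC)ccc6OC | intermediate
33 | 8-en-7-one | O1CCOC12CCC[C@H]3[C@@]2(CC[C@@]4(C)[C@H](C)CC=C5[C@@H]4CCCC5(C)C)C(=O)C=C[C@]3(C)Cc6cc(OC)ccc6OC | intermediate
34 | lithium C7 enolate (C7=C8) carrying the 9α-methyl | O1CCOC12CCC[C@H]3[C@@]2(CC[C@@]4(C)[C@H](C)CC=C5[C@@H]4CCCC5(C)C)C([O-])=C[C@H](C)[C@]3(C)Cc6cc(OC)ccc6OC.[Li+] | intermediate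
35 | 9α-methyl-7-one (methyl axial, trans to the 10β-methyl) | O1CCOC12CCC[C@H]3[C@@]2(CC[C@@]4(C)[C@H](C)CC=C5[C@@H]4CCCC5(C)C)C(=O)C[C@H](C)[C@]3(C)Cc6cc(OC)ccc6OC | intermediate
36 | C7 hydrazone of 35 | O1CCOC12CCC[C@H]3[C@@]2(CC[C@@]4(C)[C@H](C)CC=C5[C@@H]4CCCC5(C)C)C(=NN)C[C@H](C)[C@]3(C)Cc6cc(OC)ccc6OC | intermediate
37 | 9α-methyl C1 ketal with C7 as CH2 | O1CCOC12CCC[C@H]3[C@@]2(CC[C@@]4(C)[C@H](C)CC=C5[C@@H]4CCCC5(C)C)CC[C@H](C)[C@]3(C)Cc6cc(OC)ccc6OC | intermediate
38 | C1 ketone: 5α-H, 6β-tether, 9α-methyl, 10β-methyl, 10α-(2,5-dimethoxybenzyl) | O=C1CCC[C@H]2[C@@]1(CC[C@@]3(C)[C@H](C)CC=C4[C@@H]3CCCC4(C)C)CC[C@H](C)[C@]2(C)Cc5cc(OC)ccc5OC | intermediate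
39 | 2-{[(1S,2S,4aS,8aR)-1,2-dimethyl-5-methylidene-4a-{2-[(1S,2R,8aR)-1,2,5,5-tetramethyl-1,2,3,5,6,7,8,8a-octahydronaphthalen-1-yl]ethyl}decahydronaphthalen-1-yl]methyl}-1,4-dimethoxybenzene | C=C1CCC[C@H]2[C@@]1(CC[C@@]3(C)[C@H](C)CC=C4[C@@H]3CCCC4(C)C)CC[C@H](C)[C@]2(C)Cc5cc(OC)ccc5OC | intermediate
40 | corresponding 2-substituted 1,4-benzoquinone | C=C1CCC[C@H]2[C@@]1(CC[C@@]3(C)[C@H](C)CC=C4[C@@H]3CCCC4(C)C)CC[C@H](C)[C@]2(C)CC5=CC(=O)C=CC5=O | intermediate
41 | corresponding benzene-1,4-diol (hydroquinone) | C=C1CCC[C@H]2[C@@]1(CC[C@@]3(C)[C@H](C)CC=C4[C@@H]3CCCC4(C)C)CC[C@H](C)[C@]2(C)Cc5cc(O)ccc5O | intermediate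
42 | bis(pyridinium) salt of the bis(sulfate) | C=C1CCC[C@H]2[C@@]1(CC[C@@]3(C)[C@H](C)CC=C4[C@@H]3CCCC4(C)C)CC[C@H](C)[C@]2(C)Cc5cc(OS(=O)(=O)[O-])ccc5OS(=O)(=O)[O-].c1cc[nH+]cc1.c1cc[nH+]cc1 | intermediate
43 | 2-{[(1S,2S,4aS,8aR)-1,2-dimethyl-5-methylidene-4a-{2-[(1S,2R,8aR)-1,2,5,5-tetramethyl-1,2,3,5,6,7,8,8a-octahydronaphthalen-1-yl]ethyl}decahydronaphthalen-1-yl]methyl}-1,4-phenylene bis(hydrogen sulfate) (CNP0426429.4) | C=C1CCC[C@H]2[C@@]1(CC[C@@]1(C)[C@H](C)CC=C3[C@@H]1CCCC3(C)C)CC[C@H](C)[C@]2(C)Cc1cc(OS(=O)(=O)O)ccc1OS(=O)(=O)O | target

## Step count and least certain steps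

Total step count: 26. Longest linear sequence: 24 steps (steps 3–26, from 5); the diene branch (steps 1–2) joins at step 6.

**Step 6 (key step).** The dienophile is trisubstituted, so the cycloaddition may be slow enough for the diene to dimerise or decompose first. Regioselectivity and endo selectivity may also be eroded, because the bond between the fully substituted C13 and the ring terminus C18 is sterically costly. The fallback changes the order of bond formation but not the disconnection of ring C. It sets out from 4, which is combined with the unsubstituted and far more reactive (5R)-5-{[(1R,2S,5R)-menthyl]oxy}furan-2(5H)-one F1 under the same thermal conditions to give the tether-free endo cycloadduct F2. The lactone α-carbon C13 of F2 is then deprotonated with LiN(iPr)2 at −78 °C and alkylated with 2-(benzyloxy)ethyl trifluoromethanesulfonate F3, made from 2-(benzyloxy)ethanol and triflic anhydride. The electrophile should enter on the convex face, since only a cis-fused lactone can form, which puts the tether where the cycloaddition would have put it. The route is rejoined at 12.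

**Step 9.** Displacement at the neopentyl carbon on C13 may be too slow. Hydride may then attack sulfur instead, and the liberated alkoxide could close onto the neighbouring carbon to a cyclic ether or simply return the alcohol. The fallback avoids backside attack altogether. It sets out from 13, which is converted with NaH, CS2 and MeI into the bis(S-methyl dithiocarbonate) F4. Both primary positions are then deoxygenated by radical chain reduction with (Me3Si)3SiH and 2,2'-azobis(2-methylpropionitrile) in xylene at 140 °C (Barton–McCombie). The route is rejoined at 15.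

**Step 14.** Catalyst control over the two diastereotopic carbonyls may be weakened by the large C6 substituent, and the cyclisation may stall before dehydration. The fallback replaces catalyst control by separation. It sets out from 22, which is cyclised with pyrrolidine and acetic acid to a mixture of 23 and its C6 epimer F5. These are diastereomers because of the right half and can be separated by chromatography or crystallisation. The route is rejoined at 23.

**Step 22.** The C7 carbonyl lies between the quaternary C6 and a ring face occupied by the axial C9 methyl. Hydrazone formation may therefore be incomplete, and forcing conditions may lead to azine formation. The fallback replaces the ionic reduction by a radical one. It sets out from 35, which is reduced with LiAlH4 to the C7 alcohol F6 (either epimer serves), converted with NaH, CS2 and MeI into the xanthate F7, and deoxygenated with (Me3Si)3SiH and 2,2'-azobis(2-methylpropionitrile) in toluene at reflux. The route is rejoined at 37.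

## Further compounds

F1 | step 6 | (5R)-5-{[(1R,2S,5R)-menthyl]oxy}furan-2(5H)-one | O=C1C=C[C@H](O[C@@H]2C[C@H](C)CC[C@H]2C(C)C)O1
F2 | step 6 | tether-free endo cycloadduct (12 with hydrogen in place of the benzyloxyethyl group) | [C@@H]1(C4=O)[C@H]([C@H](O[C@@H]5C[C@H](C)CC[C@H]5C(C)C)O4)CC=C3[C@@H]1CCCC3(C)C
F3 | step 6 | 2-(benzyloxy)ethyl trifluoromethanesulfonate | O=S(=O)(OCCOCc1ccccc1)C(F)(F)F
F4 | step 9 | bis(S-methyl dithiocarbonate) of 13 | c1ccccc1COCC[C@@]1(COC(=S)SC)[C@H](COC(=S)SC)CC=C3[C@@H]1CCCC3(C)C
F5 | step 14 | (8aS) epimer of 23 | O=C1CCCC2=C(C)C(=O)CC[C@]12CC[C@@]3(C)[C@H](C)CC=C4[C@@H]3CCCC4(C)C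
F6 | step 22 | C7 alcohol from 35 (C7 configuration immaterial) | O1CCOC12CCC[C@H]3[C@@]2(CC[C@@]4(C)[C@H](C)CC=C5[C@@H]4CCCC5(C)C)C(O)C[C@H](C)[C@]3(C)Cc6cc(OC)ccc6OC
F7 | step 22 | S-methyl dithiocarbonate of F6 | O1CCOC12CCC[C@H]3[C@@]2(CC[C@@]4(C)[C@H](C)CC=C5[C@@H]4CCCC5(C)C)C(OC(=S)SC)C[C@H](C)[C@]3(C)Cc6cc(OC)ccc6OC
A1 | alternative 1 | left decalin acid with the carboxyl on C10, C7=C8, C1 ketal and silyloxyethyl tether | C13(OCCO3)CCC[C@H]2[C@@]1(CCO[Si](C)(C)C(C)(C)C)C=C[C@H](C)[C@]2(C(=O)O)Cc1cc(OC)ccc1OC
A2 | alternative 1 | ring-A-fused δ-lactone with a (Z)-propenyl group on C7 (C10 epimers, erased on enolisation) | C13(OCCO3)CCC[C@H]2[C@@]1(CCO[Si](C)(C)C(C)(C)C)[C@H](/C=C\C)OC(=O)C2Cc1cc(OC)ccc1OC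
A3 | alternative 2 | bis-decalin enedione with C6 set (identical with 23) | O=C1CCCC2=C(C)C(=O)CC[C@@]12CC[C@@]3(C)[C@H](C)CC=C4[C@@H]3CCCC4(C)C
A4 | alternative 2 | triketone (identical with 22) | O=C1CCCC(=O)C1(CCC(=O)CC)CC[C@@]2(C)[C@H](C)CC=C3[C@@H]2CCCC3(C)C
A5 | alternative 3 | right-half decalin with the tether as tert-butyldimethylsilyl ether | CC(C)(C)[Si](C)(C)OCC[C@@]1(C)[C@H](C)CC=C2[C@@H]1CCCC2(C)C
A6 | alternative 3 | keto aldehyde with the C16 aldehyde and the C17 ring ketone | CC(C)(C)[Si](C)(C)OCC[C@@](C)([C@H](C)CC=O)[C@H]1CCCC(C)(C)C1=O
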